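**Plan**

- Enabling feature: ring D is a 1,4-dioxygenated benzene whose C1 oxygen lies ortho to the CH2CH2 bridge to ring C, and ring C carries an oxygen para to that bridge. The ring D oxygen, ring D carbons C1 and C2 and the two bridge carbons therefore map onto the five ring atoms of a 2-aryl-5-oxygenated 2,3-dihydrobenzofuran.
- Retrosynthesis: the three ArO–CH3 bonds are cut first, then the ring D oxygen is joined back to the benzylic bridge carbon to give the dihydrofuran. The ring D carbon–CH2 bond and the O–CH bond are then cut together ([3+2]) to give 4-methoxyphenol and a ring C styrene. The styrene is cut at the vinyl C=C, at the ring B carbon–oxygen bond of the diaryl ether and at the C=C that becomes the bridge between rings A and B.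
- Forward: the ring A–ring B bridge is joined first (olefination, then diimide reduction), then the diaryl ether (copper-catalysed O-arylation), then the vinyl group (Wittig). The dihydrofuran ring closes in the anodic cycloaddition, is opened by hydrogenolysis, and demethylation finishes the route.
- Stereochemistry: the target has no stereocentre. The one centre formed at C2 of the dihydrobenzofuran is racemic and is removed when the benzylic C–O bond is cleaved.

Key step: step 5

**Route**

Step 1
Reactants: 1 diethyl (4-bromobenzyl)phosphonate; 2 3-methoxybenzaldehyde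
Product: 3 (E)-1-bromo-4-[2-(3-methoxyphenyl)ethenyl]benzene
Conditions: KOtBu, THF, 0 °C to rt
Reagents that add atoms: none
Why: Horner–Wadsworth–Emmons olefination of an aromatic aldehyde by the anion of a benzylic phosphonate is reliable and E-selective, and the alkene geometry does not matter because step 2 saturates it.

Step 2
Reactants: 3 (E)-1-bromo-4-[2-(3-methoxyphenyl)ethenyl]benzene
Product: 4 1-bromo-4-[2-(3-methoxyphenyl)ethyl]benzene
Conditions: TsNHNH2 (4 equiv), NaOAc (4 equiv), THF/H2O, reflux
Reagents that add atoms: none
Why: diimide reduction transfers two hydrogens to the stilbene C=C in a concerted manner and leaves the aryl C–Br bond alone, which hydrogenation over palladium would put at risk.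

Step 3
Reactants: 4 1-bromo-4-[2-(3-methoxyphenyl)ethyl]benzene; 5 isovanillin (3-hydroxy-4-methoxybenzaldehyde)
Product: 6 4-methoxy-3-{4-[2-(3-methoxyphenyl)ethyl]phenoxy}benzaldehyde
Conditions: CuI (10 mol%), N,N-dimethylglycine hydrochloride (30 mol%), Cs2CO3 (2 equiv), 1,4-dioxane, 100 °C, Ar
Reagents that add atoms: none
Why: Ullmann-type diaryl ether synthesis under monovalent copper catalysis with an amino acid ligand tolerates a non-enolisable aldehyde and an ortho-methoxy phenol, and 4 offers a single C–Br bond.

Step 4
Reactants: 6 4-methoxy-3-{4-[2-(3-methoxyphenyl)ethyl]phenoxy}benzaldehyde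
Product: 7 4-ethenyl-1-methoxy-2-{4-[2-(3-methoxyphenyl)ethyl]phenoxy}benzene
Conditions: Ph3PCH3Br, KOtBu, THF, 0 °C to rt; product stored cold over a trace of BHT
Reagents that add atoms: methyltriphenylphosphonium bromide, C[P+](c1ccccc1)(c1ccccc1)c1ccccc1.[Br-]
Why: Wittig methylenation of an aryl aldehyde with the unstabilised ylide is general and does not affect the aryl ethers.

Step 5
Reactants: 7 4-ethenyl-1-methoxy-2-{4-[2-(3-methoxyphenyl)ethyl]phenoxy}benzene; 8 4-methoxyphenol
Product: 11 rac-5-methoxy-2-(4-methoxy-3-{4-[2-(3-methoxyphenyl)ethyl]phenoxy}phenyl)-2,3-dihydro-1-benzofuran, via 4-methoxyphenoxonium cation 9 (not isolated), via benzylic cation 10 (not isolated)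
Conditions: controlled-potential electrolysis at the first oxidation wave of 8 (about 1.0 V vs Ag/AgCl), carbon felt anode, Pt cathode, undivided cell, LiClO4 (1.0 M) in MeNO2, AcOH (5 equiv), 8 (3 equiv), slow addition of 7, rt, about 2.2 F per mol of 7
Reagents that add atoms: none
Why: At the anode 8 loses two electrons and a proton to give phenoxonium ion 9, which the para methoxy group stabilises as an oxocarbenium ion, and the unsubstituted CH2 terminus of styrene 7 adds to the carbon ortho to its oxygen to give cation 10. This is the known oxidative formal [3+2] cycloaddition of 4-methoxyphenols with electron-rich alkenes, run anodically here as it has been with hypervalent iodine or photocatalytic oxidants. The dihydrofuran ring closes when the dienone oxygen of 10 captures the benzylic cation (cation–oxygen combination, 5-exo when counted on the quinone-methide form of the cation), and loss of a proton restores the aromaticity of ring D. The new stereocentre at C2 has no controlling element, so it forms as the racemate and is removed in step 6. The step needs the phenol to be oxidised before the styrene, which the lower potential of 8, potential control, its excess and the slow addition of 7 should secure. It also needs the aryl group to end up next to oxygen, which follows from attack through the alkene terminus and the para methoxy stabilisation of the benzylic cation on ring C, the two ortho carbons of 8 being equivalent.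

Step 6
Reactants: 11 rac-5-methoxy-2-(4-methoxy-3-{4-[2-(3-methoxyphenyl)ethyl]phenoxy}phenyl)-2,3-dihydro-1-benzofuran
Product: 12 4-methoxy-2-[2-(4-methoxy-3-{4-[2-(3-methoxyphenyl)ethyl]phenoxy}phenyl)ethyl]phenol
Conditions: H2 (3 bar), 10% Pd/C, EtOAc/AcOH, 50 °C
Reagents that add atoms: none
Why: the C2–O bond of 11 is a cyclic benzyl aryl ether, so palladium-catalysed hydrogenolysis should cleave it as in the O-debenzylation of a phenol, opening the ring and removing the stereocentre while the diaryl ether and the methyl ethers stay intact.

Step 7
Reactants: 12 4-methoxy-2-[2-(4-methoxy-3-{4-[2-(3-methoxyphenyl)ethyl]phenoxy}phenyl)ethyl]phenol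
Product: 13 2-[2-(4-hydroxy-3-{4-[2-(3-hydroxyphenyl)ethyl]phenoxy}phenyl)ethyl]benzene-1,4-diol (CNP0300581.0)
Conditions: BBr3 (6 equiv), CH2Cl2, −78 °C to rt; then H2O, 0 °C, under Ar
Reagents that add atoms: none
Why: BBr3 demethylation of aryl methyl ethers proceeds by O-complexation and bromide attack at the methyl carbon, so the diaryl ether, which has no alkyl carbon, should survive, and an oxygen-free work-up protects the hydroquinone of ring D.

**Compound list**

1 | diethyl (4-bromobenzyl)phosphonate | CCOP(=O)(Cc1ccc(Br)cc1)OCC | starting material
2 | 3-methoxybenzaldehyde | COc1cccc(C=O)c1 | starting material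
3 | (E)-1-bromo-4-[2-(3-methoxyphenyl)ethenyl]benzene | COc1cccc(/C=C/c2ccc(Br)cc2)c1 | intermediate
4 | 1-bromo-4-[2-(3-methoxyphenyl)ethyl]benzene | COc1cccc(CCc2ccc(Br)cc2)c1 | intermediate
5 | isovanillin (3-hydroxy-4-methoxybenzaldehyde) | COc1ccc(C=O)cc1O | starting material
6 | 4-methoxy-3-{4-[2-(3-methoxyphenyl)ethyl]phenoxy}benzaldehyde | COc1ccc(C=O)cc1Oc1ccc(CCc2cccc(OC)c2)cc1 | intermediate
7 | 4-ethenyl-1-methoxy-2-{4-[2-(3-methoxyphenyl)ethyl]phenoxy}benzene | C=Cc1ccc(OC)c(Oc2ccc(CCc3cccc(OC)c3)cc2)c1 | intermediate
8 | 4-methoxyphenol | COc1ccc(O)cc1 | starting material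
9 | 4-methoxyphenoxonium cation (oxocarbenium form) | C[O+]=C1C=CC(=O)C=C1 | intermediate
10 | benzylic cation, 6-(2-aryl-2-ylioethyl)-4-methoxycyclohexa-2,4-dien-1-one, aryl = 4-methoxy-3-{4-[2-(3-methoxyphenyl)ethyl]phenoxy}phenyl | COC1=CC(C[CH+]c2ccc(OC)c(Oc3ccc(CCc4cccc(OC)c4)cc3)c2)C(=O)C=C1 | intermediate
11 | rac-5-methoxy-2-(4-methoxy-3-{4-[2-(3-methoxyphenyl)ethyl]phenoxy}phenyl)-2,3-dihydro-1-benzofuran | COc1ccc2OC(Cc2c1)c1ccc(OC)c(Oc3ccc(CCc4cccc(OC)c4)cc3)c1 | intermediate
12 | 4-methoxy-2-[2-(4-methoxy-3-{4-[2-(3-methoxyphenyl)ethyl]phenoxy}phenyl)ethyl]phenol | COc1ccc(O)c(CCc2ccc(OC)c(Oc3ccc(CCc4cccc(OC)c4)cc3)c2)c1 | intermediate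
13 | 2-[2-(4-hydroxy-3-{4-[2-(3-hydroxyphenyl)ethyl]phenoxy}phenyl)ethyl]benzene-1,4-diol | Oc1cccc(CCc2ccc(Oc3cc(CCc4cc(O)ccc4O)ccc3O)cc2)c1 | target

**Step count and risks**

Total step count: 7. Longest linear sequence: 7 steps (1 to 13 through 3, 4, 6, 7, 11 and 12).

Steps most likely to fail:

Step 5. The styrene may be oxidised or protonated in competition with the phenol and then oligomerise, or the phenol may couple with itself, so that little cross-adduct forms. The fallback separates the oxidation from the bond formation. Setting out from 8, the trivalent iodine reagent PhI(OAc)2 in MeOH at 0 °C should give the quinone monoketal 4,4-dimethoxycyclohexa-2,5-dien-1-one F1, which is isolated. With styrene 7 and a Brønsted acid promoter (C6F5CO2H) in (CF3)2CHOH at rt, the ketal should ionise to the same methoxy-stabilised cation. The styrene terminus then adds ortho to the carbonyl and the oxygen closes the ring with loss of methanol. This acid-promoted formal [3+2] coupling of quinone monoketals with styrenes is known and returns to the route at 11.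

Step 6. Cleavage of the secondary, cyclic benzylic C–O bond on the catalyst surface may be slow, and forcing it risks saturating an aromatic ring. The fallback is ionic hydrogenation, setting out from 11: Et3SiH and CF3CO2H in CH2Cl2 at 0 °C to rt. The acid opens the ether to the para-methoxy-stabilised benzylic cation and the silane delivers hydride, a mechanism that needs neither a metal surface nor H2. It returns to the route at 12. No compound beyond those of the route is formed on this path (none F0).

Step 3. Oxidative addition of the unactivated bromide to copper may be slow and the phenolate of an ortho-substituted hydroxy aldehyde may bind the catalyst, so the coupling may stall or give protodebromination. The fallback replaces the Ullmann coupling by an oxidative Chan–Lam coupling. Setting out from 4, bromine–lithium exchange (nBuLi, THF, −78 °C), trapping with B(OiPr)3 and acidic work-up should give {4-[2-(3-methoxyphenyl)ethyl]phenyl}boronic acid F2. Coupling of this acid with isovanillin 5 under divalent copper (Cu(OAc)2, pyridine, 4 Å molecular sieves, CH2Cl2, air, rt) returns to the route at 6.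

**Further compounds**

F1 | step 5 | 4,4-dimethoxycyclohexa-2,5-dien-1-one | COC1(OC)C=CC(=O)C=C1
F0 | step 6 | none | none
F2 | step 3 | {4-[2-(3-methoxyphenyl)ethyl]phenyl}boronic acid | COc1cccc(CCc2ccc(cc2)B(O)O)c1
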